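**Plan**

- Retrosynthesis: the O1–C2 hemiketal bond is opened to a 1-aryl-1,2-dione whose C2 carbonyl is masked as a 1,3-dithiane; the benzo ring is then cut at C4–C5 and C3a–C7a; the chain is cut last at C2–C3 and C2–C1'.
- Enabling feature: the benzo ring (C3a, C4, C5, C6, C7, C7a) is a 2,4-dioxygenated aryl ketone, with oxygen on C7a and C6 and the C3 acyl carbon on C3a. C5–C6–C7–C7a is therefore an acetoacetate-derived bis(silyloxy)diene and C3a–C4 the alkyne of a terminal ynone.
- Forward: the chain is joined first (dithiane, farnesyl bromide, 3-(trimethylsilyl)propynal, oxidation to the ynone). The benzo ring is closed second by Diels–Alder benzannulation, and the furanone ring last by dithiane removal and 5-exo hemiketalization.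
- Stereochemistry: both E alkenes come with farnesyl bromide. C2, the only stereocentre, is a labile hemiketal that forms racemic and is then set as (R) by crystallization-induced asymmetric transformation of its cinchona alkaloid salt.

Key step: step 6

Assumption: C2 is taken to epimerise only through the ring-opened dione under amine, acid or base catalysis and to hold its configuration as the free hemiketal in the solid and in cold neutral solution; whichever pseudo-enantiomeric alkaloid delivers the (R)-epimer as the less soluble salt is used.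

"Farnesyl" means (2E,6E)-3,7,11-trimethyldodeca-2,6,10-trien-1-yl throughout.

**Route**

Step 1
Reactants: 1 1,3-dithiane; 2 (2E,6E)-farnesyl bromide
Product: 3 2-farnesyl-1,3-dithiane
Conditions: n-BuLi (1.05 equiv), THF, −30 °C; then 2, −78 → 0 °C
Reagents that add atoms: none
Why: Corey–Seebach alkylation, in which 2-lithio-1,3-dithiane should displace the primary allylic bromide by SN2 at the unhindered CH2 and leave both E alkenes untouched.

Step 2
Reactants: 3 2-farnesyl-1,3-dithiane; 4 3-(trimethylsilyl)prop-2-ynal
Product: 6 1-(2-farnesyl-1,3-dithian-2-yl)prop-2-yn-1-ol (racemic), via C-silylated alkynol lithium alkoxide 5 (not isolated)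
Conditions: n-BuLi (1.1 equiv), THF, −20 °C; 4, −78 °C; then MeOH, K2CO3 (0.2 equiv), −78 °C → rt
Reagents that add atoms: none
Why: Corey–Seebach umpolung addition of the tertiary 2-lithiodithiane to the non-enolisable ynal, followed by methoxide protodesilylation of the alkynyl C–Si bond before any ynone exists, so methanol cannot add in conjugate fashion; the carbinol centre forms racemic and is erased in step 3.

Step 3
Reactants: 6 1-(2-farnesyl-1,3-dithian-2-yl)prop-2-yn-1-ol
Product: 7 1-(2-farnesyl-1,3-dithian-2-yl)prop-2-yn-1-one
Conditions: activated MnO2 (excess), CH2Cl2, rt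
Reagents that add atoms: none
Why: MnO2 oxidation of a propargylic alcohol, which should spare the thioacetal sulfur and the chain alkenes and give an ynone that has no alpha hydrogen.

Step 4
Reactants: 8 methyl acetoacetate
Product: 9 methyl 3-(trimethylsilyloxy)but-2-enoate (E/Z mixture, of no consequence)
Conditions: TMSCl, Et3N, hexane, rt
Reagents that add atoms: chlorotrimethylsilane, C[Si](C)(C)Cl
Why: Silyl enol ether formation by O-silylation of the beta-keto ester enol under amine base.

Step 5
Reactants: 9 methyl 3-(trimethylsilyloxy)but-2-enoate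
Product: 10 (Z)-1-methoxy-1,3-bis(trimethylsilyloxy)buta-1,3-diene
Conditions: LiN(i-Pr)2, THF, −78 °C; TMSCl, −78 → 0 °C
Reagents that add atoms: chlorotrimethylsilane, C[Si](C)(C)Cl
Why: Silyl ketene acetal formation, in which gamma-deprotonation of the enol ether ester gives a dienolate that is trapped on oxygen by the silyl chloride.

Step 6
Reactants: 7 1-(2-farnesyl-1,3-dithian-2-yl)prop-2-yn-1-one; 10 (Z)-1-methoxy-1,3-bis(trimethylsilyloxy)buta-1,3-diene
Product: 12 (2,4-dihydroxyphenyl)(2-farnesyl-1,3-dithian-2-yl)methanone, via cyclohexa-1,4-diene cycloadduct 11 (not isolated)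
Conditions: 10 (2 equiv), toluene, rt → 60 °C; then 0.5 M aq. HCl, THF, 0 °C
Reagents that add atoms: none
Why: The electron-rich bis(silyloxy)diene and the electron-poor terminal ynone should combine in a thermal, strongly asynchronous normal-demand Diels–Alder reaction, in which the diene CH2 terminus (future C5) bonds to the alkyne CH (future C4) and the ketene-acetal carbon (future C7a) closes onto the acyl-bearing alkyne carbon (future C3a). The closest known reaction type is the benzannulation of 1-alkoxy-1,3-bis(silyloxy)buta-1,3-dienes with acetylenic ketones and esters, which aromatize to resorcinol derivatives by loss of the alcohol. The six-membered benzo ring is closed by the [4+2] cycloaddition itself through the two new bonds C4–C5 and C3a–C7a, and adduct 11, a mixed silyl methyl ketal at C7a, then loses methanol and both silyl groups in dilute acid to reach the aromatic ring. No stereocentre is formed. The step needs regio- and chemoselectivity: the matched polarisation of the partners (nucleophilic diene CH2, electrophilic ynone beta-carbon) places the two hydroxyls ortho and para to the ketone, the quaternary dithiane carbon makes the ketone non-enolisable and screens its carbonyl from 1,2-attack, and the absence of a Lewis acid leaves the three chain alkenes and the thioacetal untouched.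

Step 7
Reactants: 12 (2,4-dihydroxyphenyl)(2-farnesyl-1,3-dithian-2-yl)methanone
Product: 13 [2,4-bis(tert-butyldimethylsilyloxy)phenyl](2-farnesyl-1,3-dithian-2-yl)methanone
Conditions: TBSOTf (2.5 equiv), 2,6-lutidine, CH2Cl2, 0 °C → rt
Reagents that add atoms: tert-butyldimethylsilyl trifluoromethanesulfonate, CC(C)(C)[Si](C)(C)OS(=O)(=O)C(F)(F)F
Why: Silyl ether formation with the silyl triflate, reactive enough to cap the chelated ortho hydroxyl as well, so that neither phenol is exposed to the trivalent iodine oxidant of step 8.

Step 8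
Reactants: 13 [2,4-bis(tert-butyldimethylsilyloxy)phenyl](2-farnesyl-1,3-dithian-2-yl)methanone
Product: 14 (4E,8E)-1-[2,4-bis(tert-butyldimethylsilyloxy)phenyl]-5,9,13-trimethyltetradeca-4,8,12-triene-1,2-dione
Conditions: PhI(OCOCF3)2 (1.5 equiv), NaHCO3, MeCN/H2O 9:1, 0 °C
Reagents that add atoms: water, O
Why: Oxidative dithioacetal hydrolysis, in which sulfur attacks the trivalent iodine reagent, the C–S bond ionises and water is captured, a process faster than any reaction of trisubstituted alkenes or aryl silyl ethers under bicarbonate buffering.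

Step 9
Reactants: 14 (4E,8E)-1-[2,4-bis(tert-butyldimethylsilyloxy)phenyl]-5,9,13-trimethyltetradeca-4,8,12-triene-1,2-dione
Product: 16 racemic 2-farnesyl-2,6-dihydroxy-1-benzofuran-3(2H)-one, via ring-opened dihydroxyaryl 1,2-dione 15 (not isolated)
Conditions: Bu4NF/AcOH (1:1, 2.2 equiv), THF, 0 °C
Reagents that add atoms: none
Why: Buffered fluoride desilylation frees both phenols, and the C7a hydroxyl should add at once to the C2 ketone in a 5-exo-trig hemiketalization (ring–chain tautomerism that favours the cyclic form for 2-hydroxyaryl 1,2-diones); C2 forms without control as the racemate and is set in step 10.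

Step 10
Reactants: 16 racemic 2-farnesyl-2,6-dihydroxy-1-benzofuran-3(2H)-one; 17 quinidine or quinine (whichever gives the (R) product)
Product: 18 quinidinium or quininium (R)-2-farnesyl-2-hydroxy-3-oxo-2,3-dihydro-1-benzofuran-6-olate (1:1 salt)
Conditions: 17 (1.0 equiv), i-PrOAc/heptane, 45 → 5 °C, slow cooling and slurry ageing; filtration
Reagents that add atoms: none
Why: Proposed new method: the quinuclidine nitrogen should form a salt (or hydrogen-bonded 1:1 complex) at the acidic C6 phenol, a vinylogous acid through the C3 ketone, and as a general base in solution it should also catalyse ring–chain tautomerism of the hemiketal through the achiral dione 15, so the two C2 epimers of the salt interconvert in the mother liquor while the less soluble one, (R) by choice of 17, is drained from the equilibrium by crystallization and C2 is set under lattice control; a tertiary amine is chosen so that no imine can form with the dione, and the closest known reaction type is the crystallization-induced asymmetric (diastereomer) transformation of configurationally labile lactols, hemiaminals and alpha-epimerisable carbonyl compounds as salts with chiral amines.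

Step 11
Reactants: 18 quinidinium or quininium (R)-2-farnesyl-2-hydroxy-3-oxo-2,3-dihydro-1-benzofuran-6-olate
Product: 19 (R)-2-farnesyl-2,6-dihydroxy-1-benzofuran-3(2H)-one (target)
Conditions: MTBE, 0.5 M aq. citric acid, 0 °C; dry (Na2SO4); concentrate below 20 °C
Reagents that add atoms: none
Why: Acid–base salt break, in which the cold weakly acidic wash protonates the phenoxide and carries the alkaloid into water, removing the base that catalyses ring opening so that the (R) configuration fixed in the crystal should be kept.

**Compound list**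

1 | 1,3-dithiane | C1CSCSC1 | starting material
2 | (2E,6E)-farnesyl bromide | CC(C)=CCC/C(C)=C/CC/C(C)=C/CBr | starting material
3 | 2-farnesyl-1,3-dithiane | CC(C)=CCC/C(C)=C/CC/C(C)=C/CC1SCCCS1 | intermediate
4 | 3-(trimethylsilyl)prop-2-ynal | C[Si](C)(C)C#CC=O | starting material
5 | lithium 1-(2-farnesyl-1,3-dithian-2-yl)-3-(trimethylsilyl)prop-2-yn-1-olate (racemic) | CC(C)=CCC/C(C)=C/CC/C(C)=C/CC1(SCCCS1)C([O-])C#C[Si](C)(C)C.[Li+] | intermediate
6 | 1-(2-farnesyl-1,3-dithian-2-yl)prop-2-yn-1-ol (racemic) | CC(C)=CCC/C(C)=C/CC/C(C)=C/CC1(SCCCS1)C(O)C#C | intermediate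
7 | 1-(2-farnesyl-1,3-dithian-2-yl)prop-2-yn-1-one | CC(C)=CCC/C(C)=C/CC/C(C)=C/CC1(SCCCS1)C(=O)C#C | intermediate
8 | methyl acetoacetate | COC(=O)CC(C)=O | starting material
9 | methyl 3-(trimethylsilyloxy)but-2-enoate (E/Z mixture) | COC(=O)C=C(C)O[Si](C)(C)C | intermediate
10 | (Z)-1-methoxy-1,3-bis(trimethylsilyloxy)buta-1,3-diene | CO/C(O[Si](C)(C)C)=C/C(O[Si](C)(C)C)=C | intermediate
11 | (2-farnesyl-1,3-dithian-2-yl)[6-methoxy-4,6-bis(trimethylsilyloxy)cyclohexa-1,4-dien-1-yl]methanone (racemic) | CC(C)=CCC/C(C)=C/CC/C(C)=C/CC1(SCCCS1)C(=O)C1=CCC(O[Si](C)(C)C)=CC1(OC)O[Si](C)(C)C | intermediate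
12 | (2,4-dihydroxyphenyl)(2-farnesyl-1,3-dithian-2-yl)methanone | CC(C)=CCC/C(C)=C/CC/C(C)=C/CC1(SCCCS1)C(=O)c1ccc(O)cc1O | intermediate
13 | [2,4-bis(tert-butyldimethylsilyloxy)phenyl](2-farnesyl-1,3-dithian-2-yl)methanone | CC(C)=CCC/C(C)=C/CC/C(C)=C/CC1(SCCCS1)C(=O)c1ccc(O[Si](C)(C)C(C)(C)C)cc1O[Si](C)(C)C(C)(C)C | intermediate
14 | (4E,8E)-1-[2,4-bis(tert-butyldimethylsilyloxy)phenyl]-5,9,13-trimethyltetradeca-4,8,12-triene-1,2-dione | CC(C)=CCC/C(C)=C/CC/C(C)=C/CC(=O)C(=O)c1ccc(O[Si](C)(C)C(C)(C)C)cc1O[Si](C)(C)C(C)(C)C | intermediate
15 | (4E,8E)-1-(2,4-dihydroxyphenyl)-5,9,13-trimethyltetradeca-4,8,12-triene-1,2-dione | CC(C)=CCC/C(C)=C/CC/C(C)=C/CC(=O)C(=O)c1ccc(O)cc1O | intermediate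
16 | racemic 2-farnesyl-2,6-dihydroxy-1-benzofuran-3(2H)-one | CC(C)=CCC/C(C)=C/CC/C(C)=C/CC1(O)Oc2cc(O)ccc2C1=O | intermediate
17 | quinidine or quinine (hand not drawn here or in 18) | C=CC1CN2CCC1CC2C(O)c1ccnc2ccc(OC)cc12 | starting material
18 | quinidinium or quininium (R)-2-farnesyl-2-hydroxy-3-oxo-2,3-dihydro-1-benzofuran-6-olate | C=CC1C[NH+]2CCC1CC2C(O)c1ccnc2ccc(OC)cc12.CC(C)=CCC/C(C)=C/CC/C(C)=C/C[C@@]1(O)Oc2cc([O-])ccc2C1=O | intermediate
19 | (R)-2-farnesyl-2,6-dihydroxy-1-benzofuran-3(2H)-one | CC(C)=CCC/C(C)=C/CC/C(C)=C/C[C@@]1(O)Oc2cc(O)ccc2C1=O | target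

**Count**

Total steps: 11. Longest linear sequence: 9 steps (steps 1, 2, 3, 6, 7, 8, 9, 10, 11); the diene branch (steps 4 and 5) joins at step 6.

**Steps most likely to fail**

Step 10. The salt may oil out because of the lipophilic farnesyl chain, the two diastereomeric salts may not differ enough in solubility, or amine-mediated enolisation of the transient dione may erode material during ageing. The fallback uses known chemistry and sets out from racemate 16. It is resolved by preparative chromatography on a polysaccharide chiral stationary phase (amylose tris(3,5-dimethylphenylcarbamate), heptane/i-PrOH, neutral eluent, column kept cool), which delivers target 19 directly. The unwanted (S)-2-farnesyl-2,6-dihydroxy-1-benzofuran-3(2H)-one F1 is re-equilibrated to 16 with catalytic Et3N in EtOAc, freed of the amine by a cold citric acid wash and injected again.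

Step 6. The cycloaddition may stop at a Michael adduct that does not close, the diene may attack the ketone carbonyl, or the terminal ynone may oligomerise before it is consumed. The fallback forms the aryl–carbonyl bond by carbonyl addition instead; it sets out from 3 and returns at 12. Compound 3 is lithiated as in step 2 and added to 2,4-bis(methoxymethoxy)benzaldehyde F2 (from 2,4-dihydroxybenzaldehyde, MOMCl and i-Pr2NEt) to give [2,4-bis(methoxymethoxy)phenyl](2-farnesyl-1,3-dithian-2-yl)methanol F3. Parikh–Doering oxidation (SO3·pyridine, DMSO, Et3N) gives [2,4-bis(methoxymethoxy)phenyl](2-farnesyl-1,3-dithian-2-yl)methanone F4. ZnBr2 and n-PrSH in CH2Cl2 at 0 °C then remove both methoxymethyl groups without touching the thioacetal or the alkenes and give 12.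

Step 8. The trivalent iodine reagent may begin to oxidise the chain alkenes, or C–S ionisation next to the ketone may be so slow that hydrolysis stalls and sulfur is over-oxidised. The fallback separates sulfur oxidation from C–S cleavage; it sets out from 13 and returns at 14. NaIO4 in MeOH/THF/H2O at 0 °C, which does not attack alkenes, converts 13 into [2,4-bis(tert-butyldimethylsilyloxy)phenyl](2-farnesyl-1-oxido-1,3-dithian-2-yl)methanone F5 (diastereomer mixture). This dithioacetal monoxide is then hydrolysed with dilute aqueous HCl in THF at 0 °C to dione 14.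

**Further compounds**

F1 | step 10 | (S)-2-farnesyl-2,6-dihydroxy-1-benzofuran-3(2H)-one | CC(C)=CCC/C(C)=C/CC/C(C)=C/C[C@]1(O)Oc2cc(O)ccc2C1=O
F2 | step 6 | 2,4-bis(methoxymethoxy)benzaldehyde | COCOc1ccc(C=O)c(OCOC)c1
F3 | step 6 | [2,4-bis(methoxymethoxy)phenyl](2-farnesyl-1,3-dithian-2-yl)methanol (racemic) | CC(C)=CCC/C(C)=C/CC/C(C)=C/CC1(SCCCS1)C(O)c1ccc(OCOC)cc1OCOC
F4 | step 6 | [2,4-bis(methoxymethoxy)phenyl](2-farnesyl-1,3-dithian-2-yl)methanone | CC(C)=CCC/C(C)=C/CC/C(C)=C/CC1(SCCCS1)C(=O)c1ccc(OCOC)cc1OCOC
F5 | step 8 | [2,4-bis(tert-butyldimethylsilyloxy)phenyl](2-farnesyl-1-oxido-1,3-dithian-2-yl)methanone (diastereomer mixture) | CC(C)=CCC/C(C)=C/CC/C(C)=C/CC1(SCCCS1=O)C(=O)c1ccc(O[Si](C)(C)C(C)(C)C)cc1O[Si](C)(C)C(C)(C)C
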